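The flask was to be read at 2.0 d, but its readings stopped at 10.0 h, so I treated the answer as the last reading plus a correction for the Sbt still in the flask.

all flasks: Sbt 1.5 M; Spx 200 mM (held)
- winter: the very flask that is asked about, followed so far
- flask: time 2.0 d

winter run (percent of the Sbt charged)

| time / h | Sbt.Spx2 / % | Sbt / % |
|---|---|---|
| 0.833 | 1.4 | 91.7 |
| 2.00 | 4.4 | 78.6 |
| 4.00 | 10.7 | 61.0 |
| 10.0 | 22.5 | 28.2 |

(each reading ± 0.5 percentage points)

- at the start none of Spx is in solution
- Spx2 is what Spx becomes in solution

- larch: doubling the transfer coefficient of Spx, all else as stated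
- cedar: doubling the saturation concentration of Spx, all else as stated

* Sbt.Spx2 at 2.0 d, in percent of the Sbt charged
* concentration of Spx2 in solution at 5.0 h, in percent of saturation
* the change that raises the amount of Sbt.Spx2 at 2.0 d, in percent of the Sbt charged most ("none" if none brings more than 2 percentage points) (larch / cedar / none)
* amount of Sbt.Spx2 at 2.0 d, in percent of the Sbt charged, after cedar

At that last reading, Sbt and Sbt.Spx2 together made up 50.7 % of the charge, so a second route was taking Sbt somewhere unseen, and I needed the split between the routes. Between 4.00 h and 10.0 h, Sbt fell by 33 percentage points while Sbt.Spx2 rose by 12 points. I kept their ratio, 0.360, as the capture share: the Sbt.Spx2 gained per Sbt lost, a selectivity for one stretch of the run. The stretch from 2.00 h to 4.00 h gave 0.358, so the reading held steady over both stretches. In the last stretch Sbt fell with a rate constant of 0.129 h⁻¹. The 38.0 h still to run hold 7.07 half-lives at that pace, so I shared out the whole 28.2 % left at the last reading. That correction came to 10 points, less than the 22.5 % already made, and my reckoning for y was 32.6 %.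

The forecast, reckoned by rates and not by this share, gave 32.5 % (from 29.5 % to 35.5 %), 95 % of saturation at 5.0 h, cedar as the best change, and 48 % after it. Its ground for the saturation was: “Late product rate stays proportional to Sbt, so the reaction is kinetics-limited and solution stays near saturation”.

The flask gave 34.6 %, and c(Spx2) stood at 62.5 % of saturation at 5.0 h, 33 points under the forecast. The best change was cedar, which added 9.1 points against 3.7 points for larch and reached 43.8 %.

    Sbt + Spx2 → Sbt.Spx2 (k = 0.370 M⁻¹ h⁻¹)
    Sbt ⇌ Int (K = 14.0, k = 0.0910 h⁻¹)
    Spx ⇌ Spx2, rate k3*(csat - [Spx2]) (kL = 0.630 h⁻¹)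
    2 Spx2 → Pdt (k = 0.130 M⁻¹ h⁻¹)
    Spx2 + Sbt.Spx2 → Sdp (k = 0.0170 M⁻¹ h⁻¹)

In this flask, Sbt went both to Int and to Sbt.Spx2 while c(Spx2) climbed, and at 1.00 d there stood 5.47 % of Sbt beside 61.3 % of Int and 31.9 % of Sbt.Spx2. Over the next day, Sbt.Spx2 rose to 34.6 % as Int eased to 59.0 %. The capture share had put this flask 2 points lower. For the same flask read at 12 h, the share applied from the last reading gives 25.1 %; that flask, with 21.0 % of Sbt left, held 24.8 % of Sbt.Spx2.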